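**Plan**
- Retrosynthesis: remove the two acetates; take the 6β,7α-diol back to the C6 ketone of a Δ8 decalone; cut C9–C11 (enol triflate plus side-chain borane); cut C2–C3 of ring A (as an olefin); cut C4–C5 and C1–C10. This leads to 2-methylcyclohexane-1,3-dione, prenylmagnesium chloride and allyl bromide.
- Forward: ring B is the dione. It receives an allyl arm on C10 and a 1,1-dimethylallyl arm on C5; ring A is closed between the arm termini (C2=C3) and saturated in the same flask. Then C8 is methylated, C9 becomes an enol triflate, C5=C6 is hydroborated, the side chain is coupled and the C6/C7 oxygens are set.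
- Enabling feature: C1–C2–C3 of ring A is an unfunctionalised trimethylene strung between the two fully substituted carbons C10 and C4, so ring A can be made by joining two short olefin arms that both sit on ring B. The C5 carbinol formed on the way is a temporary stereocentre, erased by dehydration, so both of its epimers converge.
- Stereochemistry: C10 from an oxazaborolidine-catalysed desymmetrising reduction of the prochiral dione. C5, C6 and C7 from substrate control by the axial C20 and 4β methyl groups (α-face hydroboration, axial enolate hydroxylation at C7, α-face hydride addition at C6). 13Z from hydroxyl-directed hydroalumination–iodination of but-2-yn-1-ol.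

Key step: step 4

Remark: locants C1–C20 are those of the labdane skeleton of the target (C17 on C8, C18/C19 on C4, C20 on C10); α is the face opposite to the C20 methyl group.
Assumption: the sense of induction in step 2 is taken from the usual oxazaborolidine model, with the quaternary carbon as the large group and hydride delivery anti to the allyl group.

**Step 1**
Reactants: 1 2-methylcyclohexane-1,3-dione; 2 allyl bromide
Product: 3 2-methyl-2-(prop-2-en-1-yl)cyclohexane-1,3-dione
Conditions: NaOH (1 M aq.), Bu4NI (cat.), rt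
Reagents that add atoms: none
Why: C-alkylation of the 1,3-dione enolate at the doubly activated C2 gives the achiral, prochiral quaternary dione; any O-allyl ether returns to 3 by Claisen rearrangement on warming.

**Step 2**
Reactants: 3 2-methyl-2-(prop-2-en-1-yl)cyclohexane-1,3-dione
Product: 4 (2R,3R)-3-hydroxy-2-methyl-2-(prop-2-en-1-yl)cyclohexan-1-one
Conditions: (S)-1-methyl-3,3-diphenyltetrahydro-1H,3H-pyrrolo[1,2-c][1,3,2]oxazaborole (0.2 equiv), catecholborane (1.1 equiv), PhNEt2, toluene, −60 °C; aqueous work-up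
Reagents that add atoms: none
Why: Corey–Bakshi–Shibata reduction differentiates the two enantiotopic carbonyl groups: hydride is delivered to one carbonyl anti to the allyl group, which sets the carbinol as 3R (hydroxyl cis to allyl) and thereby fixes the quaternary carbon, the future C10, as R.

**Step 3**
Reactants: 4 (2R,3R)-3-hydroxy-2-methyl-2-(prop-2-en-1-yl)cyclohexan-1-one; 5 prenylmagnesium chloride
Product: 6 (2R,3R)-2-methyl-1-(2-methylbut-3-en-2-yl)-2-(prop-2-en-1-yl)cyclohexane-1,3-diol (both C1 epimers)
Conditions: 5 (2.5 equiv), THF, −78 → 0 °C; aq. NH4Cl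
Reagents that add atoms: none
Why: Allylic Grignard addition through a six-membered SE2′ transition state joins the γ-carbon of the prenyl unit to the hindered carbonyl carbon and so makes the C4–C5 bond with the 1,1-dimethylallyl arm in place; the first equivalent only deprotonates the hydroxyl, and the configuration of the new carbinol carbon is immaterial because it is erased in step 6.

**Step 4**
Reactants: 6 (2R,3R)-2-methyl-1-(2-methylbut-3-en-2-yl)-2-(prop-2-en-1-yl)cyclohexane-1,3-diol
Product: 8 (1R,8aR)-5,5,8a-trimethyldecahydronaphthalene-1,4a-diol (both 4a epimers), via cyclohexene diol 7 (not isolated)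
Conditions: second-generation Grubbs catalyst RuCl2(=CHPh)(H2IMes)(PCy3) (5 mol %), toluene (0.01 M), 80 °C; then H2 (5 bar), 70 °C, same flask
Reagents that add atoms: none
Why: Ring-closing olefin metathesis: the ruthenium benzylidene first exchanges with the unhindered allyl terminus to place the carbene on C2, which adds intramolecularly to the neopentyl vinyl group through a ruthenacyclobutane and expels ethene to form the C2=C3 bond; under H2 the spent carbene becomes a ruthenium hydride that saturates this only olefin, so the C2–C3 single bond of ring A results in one flask. The closest known reaction type is tandem ring-closing metathesis–hydrogenation giving cyclohexanes that carry an allylic quaternary carbon. Ring A closes as a six-membered ring by metathesis of a 1,7-diene whose two arms sit on the adjacent ring B carbons C10 and C5. No new stereocentre is formed and C10 is not touched; both C5 epimers of 6 should cyclise (to cis- and trans-fused diols) and converge in step 6. The selectivity needed is cyclisation over intermolecular metathesis, which is secured by the gem-dimethyl group at C4 and the quaternary C10 (Thorpe–Ingold effect), by the inability of the hindered vinyl group to homodimerise and by high dilution; the free hydroxyl groups are tolerated by the catalyst.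

**Step 5**
Reactants: 8 (1R,8aR)-5,5,8a-trimethyldecahydronaphthalene-1,4a-diol
Product: 9 (8aS)-4a-hydroxy-5,5,8a-trimethyloctahydronaphthalen-1(2H)-one (both 4a epimers)
Conditions: Dess–Martin periodinane, NaHCO3, CH2Cl2, rt
Reagents that add atoms: none
Why: Dess–Martin oxidation converts the secondary C9 alcohol to the ketone under buffered conditions that leave the tertiary C5 alcohol untouched and avoid retro-aldol cleavage of the resulting β-hydroxy ketone.

**Step 6**
Reactants: 9 (8aS)-4a-hydroxy-5,5,8a-trimethyloctahydronaphthalen-1(2H)-one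
Product: 10 (8aS)-5,5,8a-trimethyl-3,5,6,7,8,8a-hexahydronaphthalen-1(2H)-one
Conditions: SOCl2, pyridine, CH2Cl2, −20 → 0 °C
Reagents that add atoms: none
Why: Dehydration through the chlorosulfite (E2 elimination with pyridine) can only run towards C6 because C4 and C10 are quaternary, so both C5 epimers give the same C5=C6 olefin, which cannot move into conjugation past the quaternary C10.

**Step 7**
Reactants: 10 (8aS)-5,5,8a-trimethyl-3,5,6,7,8,8a-hexahydronaphthalen-1(2H)-one
Product: 12 (8aS)-2,5,5,8a-tetramethyl-3,5,6,7,8,8a-hexahydronaphthalen-1(2H)-one (both C2 epimers), via lithium enolate 11 (not isolated)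
Conditions: LiN(i-Pr)2, THF, −78 °C; MeI, −78 → −20 °C
Reagents that add atoms: iodomethane, CI
Why: Kinetic enolate alkylation: C8 is the only enolisable position, so the C17 methyl group enters regiospecifically; the configuration at C8 is irrelevant because C8 becomes sp2 in step 8.

**Step 8**
Reactants: 12 (8aS)-2,5,5,8a-tetramethyl-3,5,6,7,8,8a-hexahydronaphthalen-1(2H)-one
Product: 14 (8aS)-2,5,5,8a-tetramethyl-3,5,6,7,8,8a-hexahydronaphthalen-1-yl trifluoromethanesulfonate, via potassium enolate 13 (not isolated)
Conditions: KN(SiMe3)2, THF, −78 → 0 °C; PhNTf2, −78 °C → rt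
Reagents that add atoms: N-phenylbis(trifluoromethanesulfonimide), O=S(=O)(N(c1ccccc1)S(=O)(=O)C(F)(F)F)C(F)(F)F
Why: O-sulfonylation of the only possible (tetrasubstituted) enolate gives the C8=C9 enol triflate, as for 2,2,6-trimethylcyclohexanone, and at the same time masks the carbonyl group against borane in step 9.

**Step 9**
Reactants: 14 (8aS)-2,5,5,8a-tetramethyl-3,5,6,7,8,8a-hexahydronaphthalen-1-yl trifluoromethanesulfonate
Product: 16 (4S,4aS,8aS)-4-hydroxy-2,5,5,8a-tetramethyl-3,4,4a,5,6,7,8,8a-octahydronaphthalen-1-yl trifluoromethanesulfonate (5α-H and 6α-OH), via 6α-alkylborane 15 (not isolated)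
Conditions: BH3·THF, THF, 0 °C → rt; then 30% H2O2, pH 7 phosphate buffer, MeOH, 0 °C → rt
Reagents that add atoms: hydrogen peroxide, OO
Why: Hydroboration–oxidation: borane adds syn to the trisubstituted C5=C6 olefin with boron on the less substituted C6 and from the α-face, opposite to the axial C20 and 4β methyl groups, so that C5 receives its hydrogen α (trans ring fusion) and oxidation with retention gives the 6α-alcohol; the electron-poor tetrasubstituted enol triflate should not react and should survive the buffered peroxide.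

**Step 10**
Reactants: 17 but-2-yn-1-ol
Product: 19 (2Z)-3-iodobut-2-en-1-ol, via sodium alkenylalanate 18 (not isolated)
Conditions: NaAlH2(OCH2CH2OMe)2, THF, 0 °C → rt; then I2, THF, −78 °C
Reagents that add atoms: iodine, II
Why: Hydroxyl-directed trans-hydroalumination of the propargylic alcohol places aluminium on C3 in a five-membered alkoxyalanate, and iodinolysis with retention gives the Z vinyl iodide (iodine cis to CH2OH), which fixes the later 13Z geometry.

**Step 11**
Reactants: 19 (2Z)-3-iodobut-2-en-1-ol
Product: 20 tert-butyl{[(2Z)-3-iodobut-2-en-1-yl]oxy}dimethylsilane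
Conditions: TBSCl, imidazole, CH2Cl2, rt
Reagents that add atoms: tert-butyldimethylsilyl chloride, CC(C)(C)[Si](C)(C)Cl
Why: Standard silylation of the primary allylic alcohol protects it through the coupling, oxidation and enolate steps.

**Step 12**
Reactants: 20 tert-butyl{[(2Z)-3-iodobut-2-en-1-yl]oxy}dimethylsilane
Product: 21 tert-butyldimethyl{[(2Z)-3-methylpenta-2,4-dien-1-yl]oxy}silane
Conditions: CH2=CHMgBr, Pd(PPh3)4 (5 mol %), THF, 0 °C → rt
Reagents that add atoms: vinylmagnesium bromide, C=C[Mg]Br
Why: Palladium-catalysed Kumada–Corriu coupling of the alkenyl iodide with the vinyl Grignard reagent proceeds with retention of olefin geometry and should give the Z diene.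

**Step 13**
Reactants: 21 tert-butyldimethyl{[(2Z)-3-methylpenta-2,4-dien-1-yl]oxy}silane; 16 (4S,4aS,8aS)-4-hydroxy-2,5,5,8a-tetramethyl-3,4,4a,5,6,7,8,8a-octahydronaphthalen-1-yl trifluoromethanesulfonate
Product: 23 (5S,6S,10S,13Z)-15-[(tert-butyldimethylsilyl)oxy]labda-8,13-dien-6-ol (6α-OH), via homoallylic 9-BBN borane 22 (not isolated)
Conditions: 21, 9-BBN-H (0.5 M in THF), rt; then 16, PdCl2(dppf) (10 mol %), K3PO4 (3 M aq.), DMF, 60 °C
Reagents that add atoms: none
Why: 9-BBN-H adds to the terminal carbon of the monosubstituted olefin of the diene much faster than to the trisubstituted one, and the resulting primary alkylborane undergoes B-alkyl Suzuki–Miyaura coupling with the hindered enol triflate (precedent: 2,6,6-trimethylcyclohexenyl triflates) to form the C9–C11 bond, with the tetrasubstituted C8=C9 olefin and the Z side-chain olefin in place; the free 6-hydroxyl is tolerated.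

**Step 14**
Reactants: 23 (5S,6S,10S,13Z)-15-[(tert-butyldimethylsilyl)oxy]labda-8,13-dien-6-ol
Product: 24 (5S,10S,13Z)-15-[(tert-butyldimethylsilyl)oxy]labda-8,13-dien-6-one
Conditions: Dess–Martin periodinane, NaHCO3, CH2Cl2, 0 °C → rt
Reagents that add atoms: none
Why: Dess–Martin oxidation under buffered conditions should give the β,γ-unsaturated 6-ketone without epimerisation at C5 or migration of the C8=C9 olefin into conjugation.

**Step 15**
Reactants: 24 (5S,10S,13Z)-15-[(tert-butyldimethylsilyl)oxy]labda-8,13-dien-6-one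
Product: 26 (5S,7S,10S,13Z)-15-[(tert-butyldimethylsilyl)oxy]-7-hydroxylabda-8,13-dien-6-one (7α-OH), via potassium dienolate 25 (not isolated)
Conditions: KN(SiMe3)2, THF, −78 °C; 2-(phenylsulfonyl)-3-phenyloxaziridine, −78 °C; AcOH, −78 °C
Reagents that add atoms: 2-(phenylsulfonyl)-3-phenyloxaziridine, O=S(=O)(N1OC1c1ccccc1)c1ccccc1
Why: Enolate hydroxylation with an N-sulfonyloxaziridine: the base removes a C7 proton (α to the ketone and allylic, whereas the C5 proton is tertiary and flanked by two quaternary carbons), and the dienolate is oxidised at its α-carbon C7 (the γ-carbon C9 is fully substituted) by axial attack on the α-face, so that the new hydroxyl is 7α.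

**Step 16**
Reactants: 26 (5S,7S,10S,13Z)-15-[(tert-butyldimethylsilyl)oxy]-7-hydroxylabda-8,13-dien-6-one
Product: 27 (5S,6S,7S,10S,13Z)-15-[(tert-butyldimethylsilyl)oxy]labda-8,13-diene-6,7-diol (6β-OH and 7α-OH)
Conditions: NaBH4, MeOH/THF, −40 → 0 °C
Reagents that add atoms: none
Why: Borohydride reduction of the 6-ketone takes place from the α-face because the β-face is blocked by the syn-axial C20 and 4β methyl groups (as in the reduction of 7α-substituted 6-keto steroids), which gives the axial 6β-alcohol trans to the 7α-hydroxyl.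

**Step 17**
Reactants: 27 (5S,6S,7S,10S,13Z)-15-[(tert-butyldimethylsilyl)oxy]labda-8,13-diene-6,7-diol
Product: 28 (5S,6S,7S,10S,13Z)-labda-8,13-diene-6,7,15-triol
Conditions: Bu4NF, THF, 0 °C → rt
Reagents that add atoms: none
Why: Fluoride-mediated desilylation frees the primary allylic alcohol without touching the diol.

**Step 18**
Reactants: 28 (5S,6S,7S,10S,13Z)-labda-8,13-diene-6,7,15-triol
Product: 29 (5S,6S,7S,10S,13Z)-6-hydroxylabda-8,13-diene-7,15-diyl diacetate (target)
Conditions: Ac2O (2.5 equiv), pyridine, 0 °C → rt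
Reagents that add atoms: acetic anhydride, CC(=O)OC(C)=O
Why: Acylation differentiates the three hydroxyls by hindrance: the primary allylic C15 and the secondary allylic 7α-hydroxyl should be acetylated while the axial 6β-hydroxyl, 1,3-diaxial to the C20 and 4β methyl groups, stays free.

**Compound list**
1 | 2-methylcyclohexane-1,3-dione | CC1C(=O)CCCC1=O | starting material
2 | allyl bromide (3-bromoprop-1-ene) | C=CCBr | starting material
3 | 2-methyl-2-(prop-2-en-1-yl)cyclohexane-1,3-dione | C=CCC1(C)C(=O)CCCC1=O | intermediate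
4 | (2R,3R)-3-hydroxy-2-methyl-2-(prop-2-en-1-yl)cyclohexan-1-one (hydroxyl cis to allyl) | C=CC[C@@]1(C)C(=O)CCC[C@H]1O | intermediate
5 | prenylmagnesium chloride, (3-methylbut-2-en-1-yl)magnesium chloride | CC(C)=CC[Mg]Cl | starting material
6 | (2R,3R)-2-methyl-1-(2-methylbut-3-en-2-yl)-2-(prop-2-en-1-yl)cyclohexane-1,3-diol, both C1 epimers | C=CC[C@@]1(C)C(O)(C(C)(C)C=C)CCC[C@H]1O | intermediate
7 | (1R,8aR)-5,5,8a-trimethyl-1,2,3,4,4a,5,8,8a-octahydronaphthalene-1,4a-diol, both 4a epimers (ring A with C2=C3) | C[C@]12CC=CC(C)(C)C1(O)CCC[C@H]2O | intermediate (not isolated)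
8 | (1R,8aR)-5,5,8a-trimethyldecahydronaphthalene-1,4a-diol, both 4a epimers | C[C@]12CCCC(C)(C)C1(O)CCC[C@H]2O | intermediate
9 | (8aS)-4a-hydroxy-5,5,8a-trimethyloctahydronaphthalen-1(2H)-one, both 4a epimers | C[C@]12CCCC(C)(C)C1(O)CCCC2=O | intermediate
10 | (8aS)-5,5,8a-trimethyl-3,5,6,7,8,8a-hexahydronaphthalen-1(2H)-one | C[C@]12CCCC(C)(C)C1=CCCC2=O | intermediate
11 | lithium enolate of 10 (C8=C9–OLi) | C[C@]12CCCC(C)(C)C1=CCC=C2O[Li] | intermediate (not isolated)
12 | (8aS)-2,5,5,8a-tetramethyl-3,5,6,7,8,8a-hexahydronaphthalen-1(2H)-one, both C2 epimers | C[C@]12CCCC(C)(C)C1=CCC(C)C2=O | intermediate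
13 | potassium enolate of 12 (C8=C9–OK) | C[C@]12CCCC(C)(C)C1=CCC(C)=C2O[K] | intermediate (not isolated)
14 | (8aS)-2,5,5,8a-tetramethyl-3,5,6,7,8,8a-hexahydronaphthalen-1-yl trifluoromethanesulfonate | C[C@]12CCCC(C)(C)C1=CCC(C)=C2OS(=O)(=O)C(F)(F)F | intermediate
15 | 6α-boryl-5α-H enol triflate (monoalkylborane) | O=S(=O)(OC1=C(C)C[C@H](B)[C@H]2C(C)(C)CCC[C@]12C)C(F)(F)F | intermediate (not isolated)
16 | (4S,4aS,8aS)-4-hydroxy-2,5,5,8a-tetramethyl-3,4,4a,5,6,7,8,8a-octahydronaphthalen-1-yl trifluoromethanesulfonate (5α-H, 6α-OH) | O=S(=O)(OC1=C(C)C[C@H](O)[C@H]2C(C)(C)CCC[C@]12C)C(F)(F)F | intermediate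
17 | but-2-yn-1-ol | CC#CCO | starting material
18 | sodium 2,2-bis(2-methoxyethoxy)-3-methyl-2,5-dihydro-1,2-oxaluminol-2-uide (cyclic alkenylalanate) | CC1=CCO[Al-]1(OCCOC)OCCOC.[Na+] | intermediate (not isolated)
19 | (2Z)-3-iodobut-2-en-1-ol | C/C(I)=C/CO | intermediate
20 | tert-butyl{[(2Z)-3-iodobut-2-en-1-yl]oxy}dimethylsilane | C/C(I)=C/CO[Si](C)(C)C(C)(C)C | intermediate
21 | tert-butyldimethyl{[(2Z)-3-methylpenta-2,4-dien-1-yl]oxy}silane | C/C(C=C)=C/CO[Si](C)(C)C(C)(C)C | intermediate
22 | 9-[(3Z)-5-(tert-butyldimethylsilyloxy)-3-methylpent-3-en-1-yl]-9-borabicyclo[3.3.1]nonane | C/C(CCB1C2CCCC1CCC2)=C/CO[Si](C)(C)C(C)(C)C | intermediate (not isolated)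
23 | (5S,6S,10S,13Z)-15-[(tert-butyldimethylsilyl)oxy]labda-8,13-dien-6-ol (6α-OH) | C/C(CCC1=C(C)C[C@H](O)[C@H]2C(C)(C)CCC[C@]12C)=C/CO[Si](C)(C)C(C)(C)C | intermediate
24 | (5S,10S,13Z)-15-[(tert-butyldimethylsilyl)oxy]labda-8,13-dien-6-one | C/C(CCC1=C(C)CC(=O)[C@H]2C(C)(C)CCC[C@]12C)=C/CO[Si](C)(C)C(C)(C)C | intermediate
25 | potassium dienolate of 24 (C6–OK, C6=C7, C8=C9) | C/C(CCC1=C(C)C=C(O[K])[C@H]2C(C)(C)CCC[C@]12C)=C/CO[Si](C)(C)C(C)(C)C | intermediate (not isolated)
26 | (5S,7S,10S,13Z)-15-[(tert-butyldimethylsilyl)oxy]-7-hydroxylabda-8,13-dien-6-one (7α-OH) | C/C(CCC1=C(C)[C@H](O)C(=O)[C@H]2C(C)(C)CCC[C@]12C)=C/CO[Si](C)(C)C(C)(C)C | intermediate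
27 | (5S,6S,7S,10S,13Z)-15-[(tert-butyldimethylsilyl)oxy]labda-8,13-diene-6,7-diol (6β-OH, 7α-OH) | C/C(CCC1=C(C)[C@H](O)[C@@H](O)[C@H]2C(C)(C)CCC[C@]12C)=C/CO[Si](C)(C)C(C)(C)C | intermediate
28 | (5S,6S,7S,10S,13Z)-labda-8,13-diene-6,7,15-triol | C/C(CCC1=C(C)[C@H](O)[C@@H](O)[C@H]2C(C)(C)CCC[C@]12C)=C/CO | intermediate
29 | (5S,6S,7S,10S,13Z)-6-hydroxylabda-8,13-diene-7,15-diyl diacetate | CC(=O)OC/C=C(/C)CCC1=C(C)[C@H](OC(C)=O)[C@@H](O)[C@H]2C(C)(C)CCC[C@]12C | target

**Step count**
Total steps: 18. Longest linear sequence: 15 (steps 1–9 and 13–18); steps 10–12 make the side-chain fragment.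

**Steps most likely to fail**

Step 15. Oxygen transfer may go to the wrong face of the dienolate, or the base may shift the α-ketol to the conjugated 6-hydroxy-7-ketone or move the C8=C9 olefin into conjugation. The fallback sets out from 24 and returns to the route at 29. The dienolate 25 is brominated with N-bromosuccinimide at −78 °C to the 7α-bromo-6-ketone F1. NaBH4 reduces the ketone from the α-face to the trans-diaxial 6β-hydroxy-7α-bromide F2. K2CO3 in MeOH closes the 6β,7β-epoxide F3. CsOAc in AcOH/DMF opens the allylic C7–O bond with inversion (trans-diaxial opening) to the 6β-hydroxy-7α-acetate silyl ether F4. HF·pyridine removes the silyl group to give the 6β-hydroxy-7α-acetoxy-15-ol F5. Acetylation of the primary hydroxyl under the conditions of step 18 then gives 29.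

Step 9. Borane addition to the hindered C5=C6 olefin (C5 lies between two quaternary carbons) may be slow, may take place in part from the β-face, or the triflate may be lost during the oxidative work-up. The fallback sets out from 14 and returns at 16. 3-Chloroperbenzoic acid epoxidises the C5=C6 olefin from the α-face to the 5α,6α-epoxide enol triflate F6. Cp2TiCl (trivalent titanium, made from Cp2TiCl2 and Mn powder) with water as hydrogen source then opens the epoxide by homolysis of the tertiary C5–O bond and reduces the C5 radical from the α-face, which gives 16.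

Step 13. Oxidative addition and transmetalation at the hindered tetrasubstituted triflate may be sluggish, the triflate may hydrolyse, or the hydroboration of the diene may lose regiocontrol. The fallback reverses the polarity of the fragment union; it sets out from 16 and returns at 23. Stille coupling of 16 with tributyl(vinyl)stannane Bu3SnCH=CH2 (Pd(PPh3)4, LiCl, THF) gives the 9-vinyl dienol F7. Excess 9-BBN-H hydroborates its terminal vinyl group to the C12 borane F8 (the hydroxyl is borylated transiently). B-alkyl Suzuki–Miyaura coupling of F8 with iodide 20 (PdCl2(dppf), K3PO4) forms the C12–C13 bond with retention of the Z geometry and gives 23.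

**Further compounds**
F1 | step 15 | (5S,7S,10S,13Z)-7-bromo-15-[(tert-butyldimethylsilyl)oxy]labda-8,13-dien-6-one (7α-Br) | C/C(CCC1=C(C)[C@H](Br)C(=O)[C@H]2C(C)(C)CCC[C@]12C)=C/CO[Si](C)(C)C(C)(C)C
F2 | step 15 | 7α-bromo-15-[(tert-butyldimethylsilyl)oxy]labda-8,13Z-dien-6β-ol | C/C(CCC1=C(C)[C@H](Br)[C@@H](O)[C@H]2C(C)(C)CCC[C@]12C)=C/CO[Si](C)(C)C(C)(C)C
F3 | step 15 | 6β,7β-epoxy-15-[(tert-butyldimethylsilyl)oxy]labda-8,13Z-diene | C/C(CCC1=C(C)[C@H]3O[C@H]3[C@H]2C(C)(C)CCC[C@]12C)=C/CO[Si](C)(C)C(C)(C)C
F4 | step 15 | 7α-acetoxy-15-[(tert-butyldimethylsilyl)oxy]labda-8,13Z-dien-6β-ol | C/C(CCC1=C(C)[C@H](OC(C)=O)[C@@H](O)[C@H]2C(C)(C)CCC[C@]12C)=C/CO[Si](C)(C)C(C)(C)C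
F5 | step 15 | 7α-acetoxylabda-8,13Z-diene-6β,15-diol | C/C(CCC1=C(C)[C@H](OC(C)=O)[C@@H](O)[C@H]2C(C)(C)CCC[C@]12C)=C/CO
F6 | step 9 | 5α,6α-epoxide of enol triflate 14 | O=S(=O)(OC1=C(C)C[C@@H]3O[C@@]32C(C)(C)CCC[C@]12C)C(F)(F)F
F7 | step 13 | (1S,8aS)-5-ethenyl-2,2,6,8a-tetramethyl-1,2,3,4,7,8-hexahydro... 9-vinyl dienol (5α-H, 6α-OH, C8=C9, C11=C12) | C=CC1=C(C)C[C@H](O)[C@H]2C(C)(C)CCC[C@]12C
F8 | step 13 | 9-BBN borane at C12 of the 6α-hydroxy Δ8 decalin | C(CB1C2CCCC1CCC2)C3=C(C)C[C@H](O)[C@H]4C(C)(C)CCC[C@]34C
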